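**Plan**

1. Core numbering used throughout: C1 acyl bridgehead, C2(=O), C3H=C4(OH), C5 prenyl bridgehead, C6H2, C7H(prenyl), C8(CH3)(homoprenyl), C9 bridging carbonyl; ring B = C1–C2–C3–C4–C5–C9, ring A = C1–C8–C7–C6–C5–C9.
2. Retrosynthetic cuts, in order: the C1–acyl bond and the C2 oxygen, then C8–CH3 (back to a C8 carbinol), then C1–C8 (aldol) together with C5–C6 (Michael). The enone partner is cut at its C7=CH2 bond and at one α-carbon–allyl bond (back to 6-methylhept-5-en-2-one), the dione at C5–prenyl.
3. Enabling feature: C1 and C5, the two α-carbons of the C9 ketone, both lie in ring A. Ring B can therefore be bought as a cyclohexane-1,3-dione (its carbonyls become C9 and C4, with C5 between them) and ring A laid across it with the three-carbon enone unit C6=C7–C8(=O).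
4. Forward order: the acyclic enone is assembled first, ring A then closes onto ring B in one annulation. After that come C8–CH3, the C4 enol ether, the C2 carbonyl and the C1 isobutyryl group, and two masking groups are removed.
5. Stereochemistry: a chiral primary amine chooses which ring carbonyl becomes C9, which sets C5 and with it C1. The chair closure with equilibrating C7 puts OH axial at C8 and prenyl equatorial at C7. Methyl later enters the C8 cation on the same axial face, and C1 is acylated as a bridgehead that cannot invert.

Key step: step 5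

Assumption: the sense of induction of the amine in step 5 cannot be predicted with confidence; the quinine-derived amine is written, and its quinidine-derived pseudo-enantiomer is taken instead should it favour the other ring carbonyl.

**Route**

Step 1
Reactants: 1 cyclohexane-1,3-dione; 2 1-bromo-3-methylbut-2-ene (prenyl bromide)
Product: 3 2-(3-methylbut-2-enyl)cyclohexane-1,3-dione
Conditions: KOH, H2O, 0 °C → rt
Reagents that add atoms: none
Why: SN2 C-alkylation of the β-diketone enolate, favoured at carbon in water where the enolate oxygens are hydrogen-bonded; the acidic C-alkylated dione can be separated from neutral O-prenyl ether by base extraction.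

Step 2
Reactants: 4 6-methylhept-5-en-2-one; 5 1,1-dimethylhydrazine
Product: 6 6-methylhept-5-en-2-one N,N-dimethylhydrazone
Conditions: AcOH (cat.), EtOH, reflux
Reagents that add atoms: none
Why: acid-catalysed condensation of a ketone with an N,N-disubstituted hydrazine gives the dimethylhydrazone, which masks the carbonyl and prepares the regiocontrolled alkylation of the next step; the trisubstituted alkene is inert.

Step 3
Reactants: 6 6-methylhept-5-en-2-one N,N-dimethylhydrazone; 2 1-bromo-3-methylbut-2-ene (prenyl bromide)
Product: 8 2,10-dimethylundeca-2,9-dien-6-one, via alkylated hydrazone 7 (not isolated)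
Conditions: LiN(i-Pr)2, THF, 0 °C; then 2, −78 → 0 °C; then sat. aq. oxalic acid, Et2O, rt
Reagents that add atoms: water, O
Why: Corey–Enders hydrazone alkylation: the base metalates the dimethylhydrazone at the less substituted α-carbon (the methyl group), the azaenolate is mono-alkylated by the allylic bromide in SN2 fashion, and mild two-phase acid hydrolysis releases the symmetrical ketone, whose carbonyl carbon is the future C8, without touching the two trisubstituted alkenes.

Step 4
Reactants: 8 2,10-dimethylundeca-2,9-dien-6-one
Product: 11 2,10-dimethyl-7-methylideneundeca-2,9-dien-6-one, via Mannich base 9 (not isolated), via methiodide 10 (not isolated)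
Conditions: LiN(i-Pr)2, THF, −78 °C; CH2=NMe2+ I−, −78 °C → rt; then MeI, CH2Cl2, rt; then aq. NaHCO3, rt
Reagents that add atoms: dimethylmethyleneiminium iodide, C=[N+](C)C.[I-]
Why: Mannich aminomethylation of the lithium enolate, N-quaternisation and E1cB loss of trimethylamine give the α-methylene ketone; the ketone is symmetrical, so only one mono-enolate exists, and methylenation turns one homoprenyl arm into the α-prenyl branch (future C7 prenyl) while the other arm remains as the C8 homoprenyl group.

Step 5
Reactants: 3 2-(3-methylbut-2-enyl)cyclohexane-1,3-dione; 11 2,10-dimethyl-7-methylideneundeca-2,9-dien-6-one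
Product: 13 (1R,5R,7S,8S)-8-hydroxy-5,7-bis(3-methylbut-2-enyl)-8-(4-methylpent-3-enyl)bicyclo[3.3.1]nonane-4,9-dione, via triketone 12 (not isolated)
Conditions: Et3N (20 mol %), MeCN, 40 °C; then 9-amino-9-deoxy-epi-quinine (20 mol %), PhCO2H (40 mol %), toluene, 40 °C
Reagents that add atoms: none
Why: Proposed new method: amine-base Michael addition of the dione enol through C5 to the methylene carbon C6 of 11 gives triketone 12 (C5–C6 bond), in which the two ring carbonyls are enantiotopic at C5 and C7 is an epimerisable α-centre; the primary amine then condenses with one ring carbonyl (C9) to a secondary enamine whose α-carbon C1 adds to the acid-activated side-chain ketone C8 (C1–C8 bond). The closest known reactions are the racemic Michael–bridged-ketol annulation of 2-alkylcyclohexane-1,3-diones with enones and the amine-catalysed desymmetrising aldol cyclisations of prochiral triketones of the Hajos–Parrish and Wieland–Miescher type; new here is the use of the ring enamine for the bridged closure with control of absolute configuration. Ring A closes in a 6-(enolendo)-exo-trig mode through a chair. C5 is set by the catalyst's choice of carbonyl, C1 follows from C5 because the new ring can only span C9 in a cis-bridged fashion, C8 arises from the chair with homoprenyl equatorial and the carbonyl oxygen axial and hydrogen-bonded to the protonated catalyst, and C7 settles with prenyl equatorial because it should epimerise through the C8 enol faster than the ring closes. The step needs the bridged aldol to outrun the fused Robinson aldol: the side-chain ketone is α-branched and slow to form its own enamine, the ring carbonyls it would have to attack are neopentyl, and the reaction is stopped at the ketol before dehydration can drain material.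

Step 6
Reactants: 13 bridged ketol
Product: 14 8-chloro-5,7-bis(3-methylbut-2-enyl)-8-(4-methylpent-3-enyl)bicyclo[3.3.1]nonane-4,9-dione (C1, C5 and C7 as in 13; C8 as epimers)
Conditions: 1-chloro-N,N,2-trimethylprop-1-en-1-amine, CH2Cl2, 0 °C → rt
Reagents that add atoms: 1-chloro-N,N,2-trimethylprop-1-en-1-amine, CC(C)=C(Cl)N(C)C
Why: chlorodehydroxylation with an α-chloroenamine runs under neutral conditions (alkoxy-iminium chloride ion pair collapsing to the tertiary chloride and an amide), avoiding the free HCl that would add to the three trisubstituted alkenes and the base that would open the ketol by retro-aldol; the C8 configuration is immaterial because it is erased in the next step, and E1cB loss of HCl is impossible because C1 is a bridgehead.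

Step 7
Reactants: 14 tertiary chloride
Product: 15 (1R,5R,7S,8R)-8-methyl-5,7-bis(3-methylbut-2-enyl)-8-(4-methylpent-3-enyl)bicyclo[3.3.1]nonane-4,9-dione
Conditions: Me2TiCl2 (from Me2Zn + TiCl4), CH2Cl2, −78 °C
Reagents that add atoms: dimethyltitanium dichloride, C[Ti](C)(Cl)Cl
Why: Reetz methylation: the Lewis acids ionise the tertiary chloride at −78 °C and methyl is transferred within the ion pair, which should be faster than elimination and than addition to the two α-quaternary ketones at this temperature; methyl enters the planar C8 cation axially on the face remote from the C2–C4 bridge (only C6–H is 1,3-diaxial, C9 being trigonal), so homoprenyl stays equatorial, and the C9 carbonyl disfavours migration of C2 because that would place the charge at C1.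

Step 8
Reactants: 15 C8-methyl dione
Product: 16 4-methoxy-8-methyl-5,7-bis(3-methylbut-2-enyl)-8-(4-methylpent-3-enyl)bicyclo[3.3.1]non-3-en-9-one (configuration as in 15)
Conditions: KN(SiMe3)2, THF–DMPU, −78 °C; then Me2SO4, −78 → 0 °C
Reagents that add atoms: dimethyl sulfate, COS(=O)(=O)OC
Why: enolate O-alkylation: C3 is the only enolisable position (C9 is flanked by quaternary C5 and bridgehead C1), and the dissociated potassium enolate should react at oxygen with the hard sulfate electrophile in a dipolar medium, placing the methoxy group on C4 so that the coming carbonyl must appear at C2.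

Step 9
Reactants: 16 methyl enol ether
Product: 17 4-methoxy-8-methyl-5,7-bis(3-methylbut-2-enyl)-8-(4-methylpent-3-enyl)bicyclo[3.3.1]non-3-ene-2,9-dione (configuration as in 15)
Conditions: t-BuOOH, PhI(OAc)2, Cs2CO3 (cat.), EtOAc, −78 → −20 °C
Reagents that add atoms: tert-butyl hydroperoxide, CC(C)(C)OO
Why: radical allylic oxidation (hydrogen abstraction by tert-butylperoxy radical, peroxide formation and Kornblum–DeLaMare elimination), a known way from cyclic methyl enol ethers to vinylogous esters; the C2 methylene allylic to the electron-rich enol ether carries the weakest C–H bonds in the molecule.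

Step 10
Reactants: 17 vinylogous ester
Product: 18 4-methoxy-8-methyl-5,7-bis(3-methylbut-2-enyl)-8-(4-methylpent-3-enyl)-3-(trimethylsilyl)bicyclo[3.3.1]non-3-ene-2,9-dione (configuration as in 15)
Conditions: lithium 2,2,6,6-tetramethylpiperidide, Me3SiCl (in situ), THF, −78 °C
Reagents that add atoms: chlorotrimethylsilane, C[Si](C)(C)Cl
Why: directed vinylic lithiation at C3 of the β-methoxy enone with in situ silyl trapping blocks this kinetically more accessible site before the hindered bridgehead is metalated.

Step 11
Reactants: 18 C3-silyl vinylogous ester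
Product: 19 4-methoxy-8-methyl-5,7-bis(3-methylbut-2-enyl)-8-(4-methylpent-3-enyl)-1-(2-methylpropanoyl)-3-(trimethylsilyl)bicyclo[3.3.1]non-3-ene-2,9-dione (C5, C7 and C8 as in 15; acyl in place of the C1 hydrogen)
Conditions: lithium 2,2,6,6-tetramethylpiperidide, THF, −78 → −40 °C; then i-PrCOCl, −78 °C → rt
Reagents that add atoms: 2-methylpropanoyl chloride, CC(C)C(=O)Cl
Why: bridgehead lithiation–acylation: C1–H, flanked by the C2 and C9 carbonyls, is the only remaining acidic C–H and gives a pyramidal bridgehead α-keto carbanion (no enolate is possible) that is acylated with retention by necessity.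

Step 12
Reactants: 19 C1-acyl C3-silyl vinylogous ester
Product: 20 (1R,5R,7S,8R)-4-methoxy-8-methyl-5,7-bis(3-methylbut-2-enyl)-8-(4-methylpent-3-enyl)-1-(2-methylpropanoyl)bicyclo[3.3.1]non-3-ene-2,9-dione
Conditions: Bu4NF, AcOH, THF, 0 °C → rt
Reagents that add atoms: none
Why: fluoride-mediated protodesilylation of the α-silyl enone, buffered with acetic acid so that the non-enolisable C1 tricarbonyl array is not exposed to a basic nucleophile.

Step 13
Reactants: 20 O-methyl ether of the target
Product: 21 (1R,5R,7S,8R)-4-hydroxy-8-methyl-5,7-bis(3-methylbut-2-enyl)-8-(4-methylpent-3-enyl)-1-(2-methylpropanoyl)bicyclo[3.3.1]non-3-ene-2,9-dione (CNP0178130.2)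
Conditions: LiCl, DMSO, 120 °C; then dilute aq. HCl, 0 °C
Reagents that add atoms: none
Why: SN2 O-demethylation of the vinylogous methyl ester by chloride, with the β-diketonate as leaving group, under non-aqueous, non-basic conditions that should spare the C1 triketone from retro-Claisen cleavage and touch no stereocentre.

**Compound list**

1 | cyclohexane-1,3-dione | O=C1CCCC(=O)C1 | starting material
2 | 1-bromo-3-methylbut-2-ene (prenyl bromide) | CC(C)=CCBr | starting material
3 | 2-(3-methylbut-2-enyl)cyclohexane-1,3-dione | CC(C)=CCC1C(=O)CCCC1=O | intermediate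
4 | 6-methylhept-5-en-2-one | CC(C)=CCCC(C)=O | starting material
5 | 1,1-dimethylhydrazine | CN(C)N | starting material
6 | 6-methylhept-5-en-2-one N,N-dimethylhydrazone (C=N isomers, mainly E; geometry immaterial) | CC(C)=CCCC(C)=NN(C)C | intermediate
7 | 2,10-dimethylundeca-2,9-dien-6-one N,N-dimethylhydrazone (alkylated hydrazone, formed in the flask) | CC(C)=CCCC(=NN(C)C)CCC=C(C)C | intermediate
8 | 2,10-dimethylundeca-2,9-dien-6-one | CC(C)=CCCC(=O)CCC=C(C)C | intermediate
9 | 7-[(dimethylamino)methyl]-2,10-dimethylundeca-2,9-dien-6-one (Mannich base, racemic, formed in the flask) | CN(C)CC(CC=C(C)C)C(=O)CCC=C(C)C | intermediate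
10 | trimethylammonium iodide of 9 (methiodide, formed in the flask) | C[N+](C)(C)CC(CC=C(C)C)C(=O)CCC=C(C)C.[I-] | intermediate
11 | 2,10-dimethyl-7-methylideneundeca-2,9-dien-6-one | C=C(CC=C(C)C)C(=O)CCC=C(C)C | intermediate
12 | 2-(3-methylbut-2-enyl)-2-[7-methyl-2-(3-methylbut-2-enyl)-3-oxooct-6-enyl]cyclohexane-1,3-dione (triketone, C7 epimerising, formed in the flask) | CC(C)=CCCC(=O)C(CC=C(C)C)CC1(CC=C(C)C)C(=O)CCCC1=O | intermediate
13 | (1R,5R,7S,8S)-8-hydroxy-5,7-bis(3-methylbut-2-enyl)-8-(4-methylpent-3-enyl)bicyclo[3.3.1]nonane-4,9-dione (OH axial, homoprenyl and C7 prenyl equatorial on ring A) | CC(C)=CCC[C@]1(O)[C@@H](CC=C(C)C)C[C@@]2(CC=C(C)C)C(=O)[C@@H]1CCC2=O | intermediate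
14 | 8-chloro analogue of 13 (C1, C5, C7 as in 13; C8 epimers) | CC(C)=CCCC1(Cl)[C@@H](CC=C(C)C)C[C@@]2(CC=C(C)C)C(=O)[C@@H]1CCC2=O | intermediate
15 | (1R,5R,7S,8R)-8-methyl-5,7-bis(3-methylbut-2-enyl)-8-(4-methylpent-3-enyl)bicyclo[3.3.1]nonane-4,9-dione (methyl axial) | CC(C)=CCC[C@]1(C)[C@@H](CC=C(C)C)C[C@@]2(CC=C(C)C)C(=O)[C@@H]1CCC2=O | intermediate
16 | 4-methoxy-8-methyl-5,7-bis(3-methylbut-2-enyl)-8-(4-methylpent-3-enyl)bicyclo[3.3.1]non-3-en-9-one (configuration as in 15) | CC(C)=CCC[C@]1(C)[C@@H](CC=C(C)C)C[C@@]2(CC=C(C)C)C(=O)[C@@H]1CC=C2OC | intermediate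
17 | 4-methoxy-8-methyl-5,7-bis(3-methylbut-2-enyl)-8-(4-methylpent-3-enyl)bicyclo[3.3.1]non-3-ene-2,9-dione (configuration as in 15) | CC(C)=CCC[C@]1(C)[C@@H](CC=C(C)C)C[C@@]2(CC=C(C)C)C(=O)[C@@H]1C(=O)C=C2OC | intermediate
18 | 3-trimethylsilyl derivative of 17 | CC(C)=CCC[C@]1(C)[C@@H](CC=C(C)C)C[C@@]2(CC=C(C)C)C(=O)[C@@H]1C(=O)C([Si](C)(C)C)=C2OC | intermediate
19 | 1-(2-methylpropanoyl)-3-trimethylsilyl derivative of 17 | CC(C)=CCC[C@]1(C)[C@@H](CC=C(C)C)C[C@@]2(CC=C(C)C)C(=O)[C@]1(C(=O)C(C)C)C(=O)C([Si](C)(C)C)=C2OC | intermediate
20 | (1R,5R,7S,8R)-4-methoxy-8-methyl-5,7-bis(3-methylbut-2-enyl)-8-(4-methylpent-3-enyl)-1-(2-methylpropanoyl)bicyclo[3.3.1]non-3-ene-2,9-dione | CC(C)=CCC[C@]1(C)[C@@H](CC=C(C)C)C[C@@]2(CC=C(C)C)C(=O)[C@]1(C(=O)C(C)C)C(=O)C=C2OC | intermediate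
21 | (1R,5R,7S,8R)-4-hydroxy-8-methyl-5,7-bis(3-methylbut-2-enyl)-8-(4-methylpent-3-enyl)-1-(2-methylpropanoyl)bicyclo[3.3.1]non-3-ene-2,9-dione | CC(C)=CCC[C@]1(C)[C@@H](CC=C(C)C)C[C@@]2(CC=C(C)C)C(=O)[C@]1(C(=O)C(C)C)C(=O)C=C2O | target

**Step count**

Total: 13 steps. Longest linear sequence: 12 steps (from 4 through steps 2–13; the branch from 1 joins at step 5).

**Steps most likely to fail**

Step 5. The amine may condense with the side-chain ketone and drive the fused Robinson-type closure and dehydration. It may also discriminate poorly between the two ring carbonyls, or the ring may close before C7 has equilibrated. The fallback uses known chemistry and sets out again from 3 and 11. The Michael adduct is closed under achiral general-base conditions of the kind known to give bridged ketols from such triketones (catalytic 1,8-diazabicyclo[5.4.0]undec-7-ene, MeCN, 0 °C). This should give 13 as a racemate, that is, together with the enantiomeric ketol F1. The enantiomers are separated by preparative chromatography on a chiral stationary phase (amylose tris(3,5-dimethylphenylcarbamate)), and the route is rejoined at 13.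

Step 7. Methyl may be transferred to the C4 or C9 carbonyl. The ion pair may lose HCl towards C7 or the side chain, a 1,2-hydride shift from C7 may precede capture, or the nucleophile may attack the wrong face. The fallback replaces the cation by a radical and sets out from 13. The tertiary alcohol and methanol are each condensed with 3-phenylbenzoxazolium tetrafluoroborate and pyridine, giving the benzoxazoline adduct of 13 F2 and 2-methoxy-3-phenyl-2,3-dihydro-1,3-benzoxazole F3. The mixture is irradiated with blue light in the presence of [Ir(ppy)2(dtbbpy)]PF6, Ni(acac)2 and potassium hydrotris(3,5-dimethylpyrazol-1-yl)borate. β-Scission should release the C8 tertiary radical and a methyl radical, which nickel is expected to pair by SH2 substitution, methyl again arriving on the open axial face. The route is rejoined at 15 without passing through 14.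

Step 9. Hydrogen may be abstracted from the allylic positions of the three side chains, or the enol ether may be destroyed oxidatively; one step earlier, C-methylation at C3 may compete with O-methylation. The fallback sets out from 15 and bypasses steps 8 and 9. The C4 ketone is dehydrogenated (LiN(i-Pr)2, then N-tert-butylbenzenesulfinimidoyl chloride) to the C2=C3 enone F4. Nucleophilic epoxidation (t-BuOOH, 1,8-diazabicyclo[5.4.0]undec-7-ene) then gives the epoxy ketone F5. Isomerisation with Pd(PPh3)4 and 1,2-bis(diphenylphosphino)ethane in hot toluene gives the 2,4,9-trione F6. O-Methylation (Me3SiCHN2, MeOH) gives 17 together with the C2-methoxy regioisomer F7, which is separated, hydrolysed back to F6 with dilute aqueous acid and recycled. The route is rejoined at 17.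

**Further compounds**

F1 | step 5 | enantiomer of ketol 13 | CC(C)=CCC[C@@]1(O)[C@H](CC=C(C)C)C[C@]2(CC=C(C)C)C(=O)[C@H]1CCC2=O
F2 | step 7 | 3-phenyl-2,3-dihydro-1,3-benzoxazol-2-yl ether of 13 (benzoxazoline adduct) | CC(C)=CCC[C@]1(OC3Oc4ccccc4N3c3ccccc3)[C@@H](CC=C(C)C)C[C@@]2(CC=C(C)C)C(=O)[C@@H]1CCC2=O
F3 | step 7 | 2-methoxy-3-phenyl-2,3-dihydro-1,3-benzoxazole | COC1Oc2ccccc2N1c1ccccc1
F4 | step 9 | 8-methyl-5,7-bis(3-methylbut-2-enyl)-8-(4-methylpent-3-enyl)bicyclo[3.3.1]non-2-ene-4,9-dione (configuration as in 15) | CC(C)=CCC[C@]1(C)[C@@H](CC=C(C)C)C[C@@]2(CC=C(C)C)C(=O)[C@@H]1C=CC2=O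
F5 | step 9 | 2,3-epoxide of F4 (epoxide configuration immaterial) | CC(C)=CCC[C@]1(C)[C@@H](CC=C(C)C)C[C@@]2(CC=C(C)C)C(=O)[C@@H]1C3OC3C2=O
F6 | step 9 | 8-methyl-5,7-bis(3-methylbut-2-enyl)-8-(4-methylpent-3-enyl)bicyclo[3.3.1]nonane-2,4,9-trione (configuration as in 15) | CC(C)=CCC[C@]1(C)[C@@H](CC=C(C)C)C[C@@]2(CC=C(C)C)C(=O)[C@@H]1C(=O)CC2=O
F7 | step 9 | 2-methoxy-8-methyl-5,7-bis(3-methylbut-2-enyl)-8-(4-methylpent-3-enyl)bicyclo[3.3.1]non-2-ene-4,9-dione (regioisomer of 17) | CC(C)=CCC[C@]1(C)[C@@H](CC=C(C)C)C[C@@]2(CC=C(C)C)C(=O)[C@@H]1C(OC)=CC2=O
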